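**Plan**

- Retrosynthesis: ring A is opened first, at C4a–C5 (acylation of the ring-C enol-ether carbon by an acylketene stored as a dioxinone) and at C8–C8a (a vinylogous Michael bond, the C4a=C8a double bond being restored by dehydrogenation). Ring C is then cut at C2–C3 and O1–C8a into the ring-B aldehyde and Danishefsky's diene, and the two aryl–prenyl bonds are cut last to a dibromide.
- Enabling feature: O1, C2 with ring B, C3 and the C4 ketone, closed by the C4a=C8a enol-ether bond, form a 2-aryl-2,3-dihydropyran-4-one. This is the retron of an aldehyde/1-alkoxy-3-siloxydiene cycloaddition, so ring C can be built before ring A exists.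
- Forward order: ring B is dressed (O-methylation, double prenylation), ring C is closed on the aldehyde, C5–C8 are attached at C8a as a masked acetoacetyl unit, and ring A is closed and aromatised last by heat alone, which should deliver both phenols free.
- Stereochemistry: C2 is the only stereocentre. It is set by the chiral titanium catalyst when ring C forms and meets no base afterwards; the phenol that would allow retro-oxa-Michael racemisation appears only in the final, neutral step.

Key step: step 3

Assumption: the (S)-H8-BINOL ligand is taken to direct the diene to the Si face of the aldehyde, which is the face the (S)-pyranone requires (the (R)-ligand is used if the sense proves opposite); all starting materials are taken as purchased.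

**Step 1**
Reactants: 1 3,5-dibromo-4-hydroxybenzaldehyde
Product: 2 3,5-dibromo-4-methoxybenzaldehyde
Conditions: MeI, K2CO3, DMF, rt
Reagents that add atoms: iodomethane, CI
Why: Williamson O-methylation of the acidic, di-ortho-brominated phenol, to which the aldehyde is inert.

**Step 2**
Reactants: 2 3,5-dibromo-4-methoxybenzaldehyde; 3 tributyl(3-methylbut-2-en-1-yl)stannane
Product: 5 4-methoxy-3,5-bis(3-methylbut-2-en-1-yl)benzaldehyde, via monoprenyl bromide 4 (not isolated)
Conditions: 3 (2.5 equiv), Pd(PPh3)4 (5 mol%), DMF, 100 °C
Reagents that add atoms: none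
Why: Twofold Stille coupling of the electron-poor aryl bromides, in which reductive elimination from the aryl(allyl)palladium intermediate at the unsubstituted allyl terminus should give the linear prenyl groups, the aldehyde being unreactive toward the allylstannane without a Lewis acid.

**Step 3**
Reactants: 5 4-methoxy-3,5-bis(3-methylbut-2-en-1-yl)benzaldehyde; 6 Danishefsky's diene, (E)-1-methoxy-3-(trimethylsilyloxy)buta-1,3-diene
Product: 8 (2S)-2-[4-methoxy-3,5-bis(3-methylbut-2-en-1-yl)phenyl]-2,3-dihydro-4H-pyran-4-one, via aldol adduct 7 (not isolated)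
Conditions: 6 (1.5 equiv), Ti(OiPr)4 (20 mol%), (S)-H8-BINOL (22 mol%), 4 Å MS, toluene, 0 °C; then TFA (0.2 equiv), CH2Cl2, 0 °C
Reagents that add atoms: none
Why: The titanium H8-BINOLate binds the formyl oxygen of 5 and the unsubstituted diene terminus adds to the Si face of the carbonyl in a Mukaiyama-aldol event, the stepwise limit of the [4+2], which forms C2–C3 and gives silyl ether 7. Acid then closes ring C by 6-endo-trig oxa-Michael addition of the C2 oxygen to the β-methoxy enone followed by loss of methanol, which forms O1–C8a (C6 of the pyranone) without touching the C2–O bond. The closest known reaction type is the catalytic enantioselective hetero-Diels–Alder reaction of Danishefsky's diene with aromatic aldehydes. C2 is the only stereocentre and is controlled by the chiral ligand alone, since the substrate has neither a resident stereocentre nor a second donor placed for chelation (the methoxy group is remote and flanked by both prenyl groups). The step needs enantioface selectivity and chemoselectivity for the aldehyde over the prenyl double bonds; the formyl group is non-enolisable, unhindered at both ortho positions and the only Lewis-basic electrophile, and isolated trisubstituted alkenes do not react with the siloxydiene.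

**Step 4**
Reactants: 9 2,2,6-trimethyl-4H-1,3-dioxin-4-one
Product: 11 [(2,2-dimethyl-6-methylidene-6H-1,3-dioxin-4-yl)oxy]trimethylsilane, via lithium dienolate 10 (not isolated)
Conditions: LiN(iPr)2, THF, −78 °C; Me3SiCl, −78 °C to rt
Reagents that add atoms: chlorotrimethylsilane, C[Si](C)(C)Cl
Why: γ-Deprotonation of the dioxinone gives the extended enolate, whose O-silylation is the standard preparation of this vinylogous silyl ketene acetal.

**Step 5**
Reactants: 8 (2S)-2-[4-methoxy-3,5-bis(3-methylbut-2-en-1-yl)phenyl]-2,3-dihydro-4H-pyran-4-one; 11 [(2,2-dimethyl-6-methylidene-6H-1,3-dioxin-4-yl)oxy]trimethylsilane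
Product: 13 (2S)-6-[(2,2-dimethyl-4-oxo-4H-1,3-dioxin-6-yl)methyl]-2-[4-methoxy-3,5-bis(3-methylbut-2-en-1-yl)phenyl]-2,3-dihydro-4H-pyran-4-one, via silyl enol ether 12 (not isolated)
Conditions: 11 (1.5 equiv), Me3SiOTf (0.2 equiv), 2,6-di-tert-butylpyridine (0.3 equiv), CH2Cl2, −78 to −40 °C; Et3N, concentrate; Pd(OAc)2 (1.1 equiv), MeCN, rt
Reagents that add atoms: none
Why: Vinylogous Mukaiyama–Michael addition, in which Me3SiOTf turns the vinylogous ester into a 4-silyloxy oxocarbenium ion that the γ-carbon of 11 attacks axially at C6 (2,6-trans, a centre erased again at once) with silyl transfer giving enol ether 12 regiospecifically, followed by Saegusa–Ito oxidation, in which Pd(OAc)2 restores the C5=C6 double bond through β-hydride elimination of the only available hydrogen; C2 is not involved, and its C–O bond should not ionise because the twisted, di-ortho-substituted methoxy group is a poor donor.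

**Step 6**
Reactants: 13 (2S)-6-[(2,2-dimethyl-4-oxo-4H-1,3-dioxin-6-yl)methyl]-2-[4-methoxy-3,5-bis(3-methylbut-2-en-1-yl)phenyl]-2,3-dihydro-4H-pyran-4-one
Product: 15 (2S)-5,7-dihydroxy-2-[4-methoxy-3,5-bis(3-methylbut-2-en-1-yl)phenyl]-2,3-dihydro-4H-chromen-4-one, via acylketene 14 (not isolated)
Conditions: toluene (0.005 M), 110 °C
Reagents that add atoms: none
Why: Proposed new method: retro-[4+2] of the dioxinone at 110 °C expels acetone and leaves acylketene 14, whose ketene carbon lies 1,6 to the nucleophilic α-carbon (C5) of the vinylogous ester; through the enol of the β-keto ketene this is a dienylketene that should close by 6π-electrocyclisation (equivalently, polar C-acylation of the enol-ether carbon), and tautomerisation of the resulting dienone gives the phloroglucinol ring with both hydroxyls free. The closest known reactions are the intramolecular trapping of dioxinone-derived acylketenes (O-acylation to 4-hydroxy-2-pyranones), the acylketene/enol ether [4+2] cycloaddition that forms the same kind of C–C bond, and the dienylketene electrocyclisation that ends the Danheiser benzannulation. No six-ring O-acylation can compete because O1 is an ether, and the neutral medium avoids the base-induced opening of ring C that would racemise C2.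

**Compound list**

1 | 3,5-dibromo-4-hydroxybenzaldehyde | O=Cc1cc(Br)c(O)c(Br)c1 | starting material
2 | 3,5-dibromo-4-methoxybenzaldehyde | O=Cc1cc(Br)c(OC)c(Br)c1 | intermediate
3 | tributyl(3-methylbut-2-en-1-yl)stannane | CC(C)=CC[Sn](CCCC)(CCCC)CCCC | starting material
4 | 3-bromo-4-methoxy-5-(3-methylbut-2-en-1-yl)benzaldehyde | O=Cc1cc(Br)c(OC)c(CC=C(C)C)c1 | intermediate (not isolated)
5 | 4-methoxy-3,5-bis(3-methylbut-2-en-1-yl)benzaldehyde | O=Cc1cc(CC=C(C)C)c(OC)c(CC=C(C)C)c1 | intermediate
6 | Danishefsky's diene, (E)-1-methoxy-3-(trimethylsilyloxy)buta-1,3-diene | CO/C=C/C(=C)O[Si](C)(C)C | starting material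
7 | (1E,5S)-1-methoxy-5-[4-methoxy-3,5-bis(3-methylbut-2-en-1-yl)phenyl]-5-(trimethylsilyloxy)pent-1-en-3-one | CO/C=C/C(=O)C[C@H](O[Si](C)(C)C)c1cc(CC=C(C)C)c(OC)c(CC=C(C)C)c1 | intermediate (not isolated)
8 | (2S)-2-[4-methoxy-3,5-bis(3-methylbut-2-en-1-yl)phenyl]-2,3-dihydro-4H-pyran-4-one | O=C1C=CO[C@H](c2cc(CC=C(C)C)c(OC)c(CC=C(C)C)c2)C1 | intermediate
9 | 2,2,6-trimethyl-4H-1,3-dioxin-4-one | CC1=CC(=O)OC(C)(C)O1 | starting material
10 | lithium 2,2-dimethyl-6-methylidene-6H-1,3-dioxin-4-olate | [Li]OC1=CC(=C)OC(C)(C)O1 | intermediate (not isolated)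
11 | [(2,2-dimethyl-6-methylidene-6H-1,3-dioxin-4-yl)oxy]trimethylsilane | C=C1C=C(O[Si](C)(C)C)OC(C)(C)O1 | intermediate
12 | 6-{[(2R,6S)-6-[4-methoxy-3,5-bis(3-methylbut-2-en-1-yl)phenyl]-4-(trimethylsilyloxy)-5,6-dihydro-2H-pyran-2-yl]methyl}-2,2-dimethyl-4H-1,3-dioxin-4-one (2,6-trans) | C[Si](C)(C)OC1=C[C@@H](CC2=CC(=O)OC(C)(C)O2)O[C@H](c3cc(CC=C(C)C)c(OC)c(CC=C(C)C)c3)C1 | intermediate (not isolated)
13 | (2S)-6-[(2,2-dimethyl-4-oxo-4H-1,3-dioxin-6-yl)methyl]-2-[4-methoxy-3,5-bis(3-methylbut-2-en-1-yl)phenyl]-2,3-dihydro-4H-pyran-4-one | O=C1C=C(CC2=CC(=O)OC(C)(C)O2)O[C@H](c3cc(CC=C(C)C)c(OC)c(CC=C(C)C)c3)C1 | intermediate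
14 | 4-[(2S)-2-[4-methoxy-3,5-bis(3-methylbut-2-en-1-yl)phenyl]-4-oxo-3,4-dihydro-2H-pyran-6-yl]but-1-ene-1,3-dione | O=C=CC(=O)CC1=CC(=O)C[C@@H](c2cc(CC=C(C)C)c(OC)c(CC=C(C)C)c2)O1 | intermediate (not isolated)
15 | (2S)-5,7-dihydroxy-2-[4-methoxy-3,5-bis(3-methylbut-2-en-1-yl)phenyl]-2,3-dihydro-4H-chromen-4-one | COc1c(CC=C(C)C)cc([C@@H]2CC(=O)c3c(O)cc(O)cc3O2)cc1CC=C(C)C | target

**Totals**

Total step count: 6. Longest linear sequence: 5 steps (steps 1, 2, 3, 5 and 6); step 4 is a one-step side branch.

**Steps most likely to fail**

Step 6 (the proposed step). The acylketene may be consumed by dimerisation, or by intermolecular O-acylation of phenol groups of product already formed, before it closes onto the pyranone carbon. The fallback uses known reaction types only and sets out from 13. The thermolysis is run in toluene containing methanol (110 °C), so that the ketene is intercepted as methyl 4-[(2S)-2-[4-methoxy-3,5-bis(3-methylbut-2-en-1-yl)phenyl]-4-oxo-3,4-dihydro-2H-pyran-6-yl]-3-oxobutanoate F1. This enol-ether form of a 3,5,7-triketo ester is then cyclised in the Claisen mode with Mg(OMe)2 in MeOH at or below room temperature, as in biomimetic cyclisations of polyketo esters to acylphloroglucinols. The extended enolate formed at the doubly activated CH2 acylates through C5 of the pyranone; the aldol mode would require a bridged arene and is excluded. Mild acidification should return the route at 15. The base treatment is kept short and cold and the enantiomeric purity is checked, because alkoxide can open ring C.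

Step 5. The labile trimethylsilyl enol ether may be protodesilylated before the oxidation, or palladium may engage the prenyl double bonds; either leaves the saturated ketone, which cannot be dehydrogenated regioselectively. The fallback installs the oxidation level before the C–C bond and sets out from 8. α-Iodination (I2, pyridine, CH2Cl2, 0 °C) should give (2S)-5-iodo-2-[4-methoxy-3,5-bis(3-methylbut-2-en-1-yl)phenyl]-2,3-dihydro-4H-pyran-4-one F2. BF3·OEt2-promoted vinylogous Mukaiyama–Michael addition of 11 (CH2Cl2, −78 °C, aqueous work-up) should then give the α-iodo ketone 6-{[(2R,3R,6S)-3-iodo-6-[4-methoxy-3,5-bis(3-methylbut-2-en-1-yl)phenyl]-4-oxotetrahydro-2H-pyran-2-yl]methyl}-2,2-dimethyl-4H-1,3-dioxin-4-one F3 (its C3 epimer would serve equally). DBU (CH2Cl2, 0 °C) then removes hydrogen iodide across the former C5–C6 bond and returns the route at 13, without palladium and without a silyl enol ether that has to survive.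

Step 3. Enantioface discrimination may be insufficient for this aldehyde, or the acid used for ring closure may add to the prenyl double bonds. The fallback replaces Lewis-acid catalysis by hydrogen-bond catalysis with an aminosiloxydiene and sets out from 5. Cycloaddition with commercial (E)-1-(dimethylamino)-3-(tert-butyldimethylsilyloxy)buta-1,3-diene in toluene at −40 °C is catalysed by the antipode of the TADDOL diol (α,α,α′,α′-tetra(1-naphthyl)-2,2-dimethyl-1,3-dioxolane-4,5-dimethanol) that gives Si-face addition. It should give the concerted cycloadduct (2R,6S)-4-(tert-butyldimethylsilyloxy)-6-[4-methoxy-3,5-bis(3-methylbut-2-en-1-yl)phenyl]-N,N-dimethyl-5,6-dihydro-2H-pyran-2-amine F4 (2,6-cis expected; the aminal centre is lost in the next operation). Acetyl chloride at −78 °C then expels the amine as its acetamide and the silyl group as its chloride, returning the route at 8 without any protic acid.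

**Further compounds**

F1 | step 6 | methyl 4-[(2S)-2-[4-methoxy-3,5-bis(3-methylbut-2-en-1-yl)phenyl]-4-oxo-3,4-dihydro-2H-pyran-6-yl]-3-oxobutanoate | COC(=O)CC(=O)CC1=CC(=O)C[C@@H](c2cc(CC=C(C)C)c(OC)c(CC=C(C)C)c2)O1
F2 | step 5 | (2S)-5-iodo-2-[4-methoxy-3,5-bis(3-methylbut-2-en-1-yl)phenyl]-2,3-dihydro-4H-pyran-4-one | O=C1C(I)=CO[C@H](c2cc(CC=C(C)C)c(OC)c(CC=C(C)C)c2)C1
F3 | step 5 | 6-{[(2R,3R,6S)-3-iodo-6-[4-methoxy-3,5-bis(3-methylbut-2-en-1-yl)phenyl]-4-oxotetrahydro-2H-pyran-2-yl]methyl}-2,2-dimethyl-4H-1,3-dioxin-4-one | O=C1[C@H](I)[C@@H](CC2=CC(=O)OC(C)(C)O2)O[C@H](c3cc(CC=C(C)C)c(OC)c(CC=C(C)C)c3)C1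
F4 | step 3 | (2R,6S)-4-(tert-butyldimethylsilyloxy)-6-[4-methoxy-3,5-bis(3-methylbut-2-en-1-yl)phenyl]-N,N-dimethyl-5,6-dihydro-2H-pyran-2-amine | CN(C)[C@H]1C=C(O[Si](C)(C)C(C)(C)C)C[C@@H](c2cc(CC=C(C)C)c(OC)c(CC=C(C)C)c2)O1
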